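Per minute, each run turns over a steady fraction of the starting material it still holds, and that fraction is what we compare between runs.

| flask | starting material | coupling partner | protic impurity | free catalyst | stray impurity | remark |
|---|---|---|---|---|---|---|
| Wednesday's | 10 mM | 12 mM | 0.50 mM | 0.10 mM | 77 µM | run made earlier |
| Thursday's | 10 mM | 12 mM | 0.50 mM | 0.15 mM | 77 µM | run made earlier |
| flask | 10 mM | 12.0 mM | 0.500 mM | 0.20 mM | 77 µM |  |

| run | time / min | product / % |
|---|---|---|
| Wednesday's | 0.200 | 5.4 |
| Wednesday's | 0.667 | 14.2 |
| Wednesday's | 1.00 | 21.5 |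
| Wednesday's | 1.50 | 30.3 |
| Wednesday's | 2.50 | 45.4 |
| Thursday's | 0.200 | 13.7 |
| Thursday's | 0.667 | 40.6 |
| Thursday's | 1.00 | 53.6 |
| Thursday's | 1.50 | 69.2 |
| Thursday's | 2.50 | 85.3 |

(scatter of a reading: 0.3 percentage points)

* factor on the rate of making product when 30 % of the starting material are converted if free catalyst is charged twice over
* factor on the rate when 30 % of the starting material are converted if free catalyst is charged at 1.0 mM instead



We read that fraction from the last reading of each run:

Wednesday: −ln(1 − 45.4 %) / 2.50 min = 0.242 min⁻¹
Thursday: −ln(1 − 85.3 %) / 2.50 min = 0.767 min⁻¹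

The readings at 1.00 min give 0.242 min⁻¹ and 0.768 min⁻¹, so the runs look pseudo-first-order in starting material. At equal conversion, then, the factor on the rate is the factor on this constant.

The catalyst charge rose 1.50-fold but the constant rose 3.17-fold, which is more than in proportion. A straight line through both runs reaches zero rate at a charge of

(0.767 min⁻¹ × 0.10 mM − 0.242 min⁻¹ × 0.15 mM) / (0.767 min⁻¹ − 0.242 min⁻¹) = 0.0769 mM.

Two runs and two unknowns make this the weak link, so we replace it with a charged amount: we assume that the stray impurity, 77 µM, removes catalyst one for one, count that step as over at the start, and let the constant follow the catalyst that survives. We call what it leaves the live share, the fraction of the catalyst charge that survives the stray impurity. This predicts Thursday over Wednesday from the charges as 3.17, against the 3.17 read.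

Live share at 0.20 mM: 61.5 %
Charge doubled: 2 × 80.8 % / 61.5 % = 2.63
At 1.0 mM: 5.00 × 92.3 % / 61.5 % = 7.50

The forecast gave 2.63 (2.3 to 2.85) and 7.5 (4 to 8.3), holding that the stray impurity “evidently kills catalyst stoichiometrically”.

The simulation gives 2.64 and 7.70.

    free catalyst + stray impurity → spent catalyst (k = 72000 L mol⁻¹ s⁻¹)
    coupling partner + protic impurity → quenched reagent (k = 120 L mol⁻¹ s⁻¹)
    coupling partner + catalyst intermediate B ⇌ catalyst intermediate C (K = 31.0 L mol⁻¹, k = 2600 L mol⁻¹ s⁻¹)
    catalyst intermediate A ⇌ catalyst intermediate B (K = 2.20, k = 56.0 s⁻¹)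
    catalyst intermediate D → free catalyst + product (k = 5.80 s⁻¹)
    starting material + free catalyst ⇌ catalyst intermediate A (K = 36.0 L mol⁻¹, k = 590 L mol⁻¹ s⁻¹)
    catalyst intermediate C → catalyst intermediate D (k = 87.0 s⁻¹)

In this flask free catalyst is lost to the stray impurity at 330 min⁻¹ with the stray impurity as charged, a half-life of 0.126 s, far shorter than the 0.276 min the flask takes to reach 30 % conversion. By 0.400 min in this flask the stray impurity stands at 0 % and spent catalyst at 38.5 % of the catalyst charged, which leaves the live share of 61.5 %; in the flask charged with 1.0 mM the live share is 92.3 %, and at the same conversion free catalyst is 54.0 % of the catalyst.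

Readings and results are calculated for an exercise.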